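**Retrosynthetic overview**

1. Target 21 comes from (S)-5,7-dihydroxy-8-prenylflavanone 19 by 7-O-prenylation (the 5-OH is tied up in the hydrogen bond to C4=O); 19 comes from bis-acetal 18, and 18 from flavone 16 by enantioselective 1,4-reduction of C2=C3.
2. Ring C of 16 is opened at C8a–O1, C4a–C4 and O1–C2, giving the ring A aryne 14 (triple bond C4a≡C8a) and 3-phenylpropiolic acid 13.
3. Feature used: C4a (which carries the C4 acyl carbon) and C8a (which carries O1) are adjacent ring A carbons lying between the C5 oxygen and the C8 prenyl group, the pattern that a 3-alkoxyaryne takes up with fixed orientation.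
4. Aryne precursor 12 comes from phloroglucinol 1: bis-MOM ether, N-isopropyl carbamate, two ortho-lithiations in one flask (silicon to C4a, then prenyl to C8), then carbamate cleavage and triflation.
5. Ring order: ring A (phloroglucinol) and ring B (phenyl of 13) are bought; ring C is closed in step 5.

Key step: step 5

Remark: the C7 oxygen is carried as a methoxymethyl ether and prenylated last, so that symmetry (steps 1 to 3) and the C5–OH···O=C4 hydrogen bond (step 8) tell the three ring A oxygens apart. Which antipode of the bisphosphine gives Re-face hydride delivery in step 6 is assumed and would be fixed by a trial on flavone itself.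

**Route**

Step 1
Reactants: 1 phloroglucinol
Product: 2 3,5-bis(methoxymethoxy)phenol
Conditions: MOMCl (2 equiv), i-Pr2NEt, DMF, 0 °C → rt; chromatography
Reagents that add atoms: chloromethyl methyl ether COCCl
Why: O-alkylation of the phenoxide with the chloromethyl ether (Williamson type) should give the bis-ether as the main component of a statistical mixture, from which the mono- and tris-ethers are removed by chromatography and the mono-ether can be resubmitted.

Step 2
Reactants: 2 3,5-bis(methoxymethoxy)phenol
Product: 3 3,5-bis(methoxymethoxy)phenyl N-isopropylcarbamate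
Conditions: i-PrNCO, Et3N (cat.), CH2Cl2, rt
Reagents that add atoms: isopropyl isocyanate CC(C)N=C=O
Why: Base-catalysed addition of the only free phenol to the isocyanate gives the N-isopropyl carbamate, which directs both metalations and can later be removed without acid.

Step 3
Reactants: 3 3,5-bis(methoxymethoxy)phenyl N-isopropylcarbamate; 4 1-bromo-3-methylbut-2-ene (prenyl bromide)
Product: 10 3,5-bis(methoxymethoxy)-2-(3-methylbut-2-enyl)-6-(trimethylsilyl)phenyl N-isopropylcarbamate, via N-TBS carbamate 5 (not isolated), via ortho-lithio N-TBS carbamate 6 (not isolated), via N-TBS 2-trimethylsilyl carbamate 7 (not isolated), via 6-lithio N-TBS silyl carbamate 8 (not isolated), via N-TBS prenylated silyl carbamate 9 (not isolated)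
Conditions: TBSOTf (1.05 equiv), TMEDA, Et2O, 0 °C → rt; n-BuLi (2.1 equiv), TMEDA, −78 °C; TMSCl (1.0 equiv), −78 → −20 °C; n-BuLi (1.1 equiv), −78 °C; prenyl bromide (1.5 equiv), −78 °C → rt; brief aq NaHSO4 work-up
Reagents that add atoms: chlorotrimethylsilane C[Si](C)(C)Cl; tert-butyldimethylsilyl trifluoromethanesulfonate CC(C)(C)[Si](C)(C)OS(=O)(=O)C(F)(F)F (its silyl group is in 5 to 9 only)
Why: Directed ortho-metalation with in situ N-silylation, run twice in one flask: the N-silyl carbamate is the strongest director on the ring, so n-BuLi (its first equivalent is spent on the TMEDA triflate salt left by the N-silylation) should remove the proton between the carbamate and an acetal oxygen (two equivalent sites, the future C4a) in preference to the one between the two acetals, TMSCl traps the aryllithium, the second charge of n-BuLi metalates the only remaining position beside the carbamate (also flanked by an acetal oxygen, the future C8), SN2 alkylation at the primary carbon of prenyl bromide follows, and because the N–Si bond is kept until the work-up and silicon goes in first, the nitrogen is silylated only once and no lithiation is run on a compound that carries a benzylic-allylic CH2.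

Step 4
Reactants: 10 3,5-bis(methoxymethoxy)-2-(3-methylbut-2-enyl)-6-(trimethylsilyl)phenyl N-isopropylcarbamate
Product: 12 3,5-bis(methoxymethoxy)-2-(3-methylbut-2-enyl)-6-(trimethylsilyl)phenyl trifluoromethanesulfonate, via silyl phenol 11 (not isolated)
Conditions: Et2NH, DBU, MeCN, 40 °C; then PhNTf2, rt
Reagents that add atoms: N-phenylbis(trifluoromethanesulfonimide) O=S(=O)(N(c1ccccc1)S(=O)(=O)C(F)(F)F)C(F)(F)F
Why: E1cB cleavage of the N–H carbamate (DBU deprotonates nitrogen, the isocyanate is trapped by Et2NH as a urea) frees the hindered phenoxide without acid and without a nucleophile at silicon, and PhNTf2 triflates it in the same flask to give the ortho-silylaryl triflate.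

Step 5
Reactants: 12 3,5-bis(methoxymethoxy)-2-(3-methylbut-2-enyl)-6-(trimethylsilyl)phenyl trifluoromethanesulfonate; 13 3-phenylpropiolic acid
Product: 16 5,7-bis(methoxymethoxy)-8-(3-methylbut-2-enyl)-2-phenyl-4H-chromen-4-one, via aryne 14 (not isolated), via ortho-hydroxyaryl ynone 15 (not isolated)
Conditions: CsF (4 equiv), THF, 125 °C, sealed tube
Reagents that add atoms: none
Why: Fluoride removes the silyl group and triflate leaves to give aryne 14 (C4a≡C8a); cesium 3-phenylpropiolate adds through oxygen to C8a, the aryl anion at C4a attacks the carboxyl carbon through a four-membered alkoxide, and collapse of that intermediate gives the ortho-acyl phenoxide of 15, so that C8a–O1 and C4a–C4 are formed by a formal insertion of the aryne into the carboxyl C–O bond. The closest known reaction type is the insertion of arynes from ortho-silylaryl triflates into the C–O bond of carboxylic acids, which with 3-arylpropiolic acids runs on to flavones. Ring C is then closed by 6-endo-dig oxa-Michael addition of the C8a phenoxide to the ynone β-carbon (O1–C2), the mode favoured in aprotic medium because it leads to a stabilised allenolate, whereas 5-exo closure would leave a vinyl anion that finds no proton. No stereocenter is formed. The step needs oxygen at C8a and the acyl group at C4a: the C5 methoxymethoxy group next to the triple bond polarises and distorts the aryne so that the nucleophile enters at the remote carbon C8a and the carbanion develops at C4a beside the inductively withdrawing oxygen, an effect that in 3-alkoxy- and 3,5-dialkoxyarynes should outweigh both the weak opposing bias of the C7 oxygen and the steric demand of the C8 prenyl group. It also needs acyl transfer to outrun protonation of the aryl anion, which the intramolecular four-centre path, the aprotic solvent and the acid being held as its cesium salt should secure.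

Step 6
Reactants: 16 5,7-bis(methoxymethoxy)-8-(3-methylbut-2-enyl)-2-phenyl-4H-chromen-4-one
Product: 18 (S)-5,7-bis(methoxymethoxy)-8-(3-methylbut-2-enyl)-2-phenylchroman-4-one, via silyl enol ether 17 (not isolated)
Conditions: Cu(OAc)2 (5 mol %), (S)-DTBM-SEGPHOS (5.5 mol %), (EtO)2MeSiH, toluene, 0 °C → rt; then dilute HCl, THF, 0 °C
Reagents that add atoms: diethoxy(methyl)silane CCO[SiH](C)OCC (its silyl group is in 17 only)
Why: Copper hydride-catalysed asymmetric conjugate reduction of the chromone enone: the bisphosphine-bound CuH should deliver hydride to the Re face of C2 to set (S)-C2, the enolate is trapped as silyl enol ether 17 (which shields C4 from over-reduction and the ring from opening) and is hydrolysed on work-up, and the isolated trisubstituted prenyl alkene does not react with CuH.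

Step 7
Reactants: 18 (S)-5,7-bis(methoxymethoxy)-8-(3-methylbut-2-enyl)-2-phenylchroman-4-one
Product: 19 (S)-5,7-dihydroxy-8-(3-methylbut-2-enyl)-2-phenylchroman-4-one
Conditions: HCl (3 M aq), MeOH, rt → 40 °C, stopped at full conversion
Reagents that add atoms: none
Why: Acid-catalysed acetal methanolysis should remove both MOM groups (the C5 acetal, peri to C4=O, first); dilute acid near room temperature is chosen so that the C8 prenyl alkene is not protonated, and C2 is not epimerised because ring opening of a flavanone is a base-promoted process.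

Step 8
Reactants: 19 (S)-5,7-dihydroxy-8-(3-methylbut-2-enyl)-2-phenylchroman-4-one; 20 3-methylbut-2-en-1-ol (prenol)
Product: 21 (S)-5-hydroxy-7-(3-methylbut-2-enyloxy)-8-(3-methylbut-2-enyl)-2-phenylchroman-4-one
Conditions: PPh3, DIAD, THF, 0 °C → rt
Reagents that add atoms: none
Why: Mitsunobu etherification: only the acidic, non-chelated 7-OH should be alkylated (the 5-OH is held in the hydrogen bond to C4=O), substitution takes place at the primary carbon of prenol, and the neutral medium avoids the base-induced ring opening that would racemise C2.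

**Compound list**

1 | phloroglucinol | Oc1cc(O)cc(O)c1 | starting material
2 | 3,5-bis(methoxymethoxy)phenol | COCOc1cc(O)cc(OCOC)c1 | intermediate
3 | 3,5-bis(methoxymethoxy)phenyl N-isopropylcarbamate | CC(C)NC(=O)Oc1cc(OCOC)cc(OCOC)c1 | intermediate
4 | 1-bromo-3-methylbut-2-ene (prenyl bromide) | CC(C)=CCBr | starting material
5 | 3,5-bis(methoxymethoxy)phenyl N-(tert-butyldimethylsilyl)-N-isopropylcarbamate | CC(C)N(C(=O)Oc1cc(OCOC)cc(OCOC)c1)[Si](C)(C)C(C)(C)C | intermediate (not isolated)
6 | 2-lithio-3,5-bis(methoxymethoxy)phenyl N-(tert-butyldimethylsilyl)-N-isopropylcarbamate | CC(C)N(C(=O)Oc1cc(OCOC)cc(OCOC)c1[Li])[Si](C)(C)C(C)(C)C | intermediate (not isolated)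
7 | 3,5-bis(methoxymethoxy)-2-(trimethylsilyl)phenyl N-(tert-butyldimethylsilyl)-N-isopropylcarbamate | CC(C)N(C(=O)Oc1cc(OCOC)cc(OCOC)c1[Si](C)(C)C)[Si](C)(C)C(C)(C)C | intermediate (not isolated)
8 | 2-lithio-3,5-bis(methoxymethoxy)-6-(trimethylsilyl)phenyl N-(tert-butyldimethylsilyl)-N-isopropylcarbamate | CC(C)N(C(=O)Oc1c([Li])c(OCOC)cc(OCOC)c1[Si](C)(C)C)[Si](C)(C)C(C)(C)C | intermediate (not isolated)
9 | 3,5-bis(methoxymethoxy)-2-(3-methylbut-2-enyl)-6-(trimethylsilyl)phenyl N-(tert-butyldimethylsilyl)-N-isopropylcarbamate | CC(C)N(C(=O)Oc1c(CC=C(C)C)c(OCOC)cc(OCOC)c1[Si](C)(C)C)[Si](C)(C)C(C)(C)C | intermediate (not isolated)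
10 | 3,5-bis(methoxymethoxy)-2-(3-methylbut-2-enyl)-6-(trimethylsilyl)phenyl N-isopropylcarbamate | CC(C)NC(=O)Oc1c(CC=C(C)C)c(OCOC)cc(OCOC)c1[Si](C)(C)C | intermediate
11 | 3,5-bis(methoxymethoxy)-2-(3-methylbut-2-enyl)-6-(trimethylsilyl)phenol | Oc1c(CC=C(C)C)c(OCOC)cc(OCOC)c1[Si](C)(C)C | intermediate (not isolated)
12 | 3,5-bis(methoxymethoxy)-2-(3-methylbut-2-enyl)-6-(trimethylsilyl)phenyl trifluoromethanesulfonate | CC(C)=CCc1c(OCOC)cc(OCOC)c([Si](C)(C)C)c1OS(=O)(=O)C(F)(F)F | intermediate
13 | 3-phenylpropiolic acid | OC(=O)C#Cc1ccccc1 | starting material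
14 | 3,5-bis(methoxymethoxy)-6-(3-methylbut-2-enyl)-1,2-didehydrobenzene (ring A aryne, C4a≡C8a) | CC(C)=CCC1=C(OCOC)C=C(OCOC)C#C1 | intermediate (not isolated)
15 | 1-[2-hydroxy-4,6-bis(methoxymethoxy)-3-(3-methylbut-2-enyl)phenyl]-3-phenylprop-2-yn-1-one | CC(C)=CCc1c(OCOC)cc(OCOC)c(C(=O)C#Cc2ccccc2)c1O | intermediate (not isolated)
16 | 5,7-bis(methoxymethoxy)-8-(3-methylbut-2-enyl)-2-phenyl-4H-chromen-4-one | CC(C)=CCc1c(OCOC)cc(OCOC)c2c1oc(-c1ccccc1)cc2=O | intermediate
17 | (S)-4-[diethoxy(methyl)silyloxy]-5,7-bis(methoxymethoxy)-8-(3-methylbut-2-enyl)-2-phenyl-2H-chromene | CC(C)=CCc1c(OCOC)cc(OCOC)c2c1O[C@H](c1ccccc1)C=C2O[Si](C)(OCC)OCC | intermediate (not isolated)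
18 | (S)-5,7-bis(methoxymethoxy)-8-(3-methylbut-2-enyl)-2-phenylchroman-4-one | CC(C)=CCc1c(OCOC)cc(OCOC)c2c1O[C@H](c1ccccc1)CC2=O | intermediate
19 | (S)-5,7-dihydroxy-8-(3-methylbut-2-enyl)-2-phenylchroman-4-one | CC(C)=CCc1c(O)cc(O)c2c1O[C@H](c1ccccc1)CC2=O | intermediate
20 | 3-methylbut-2-en-1-ol (prenol) | CC(C)=CCO | starting material
21 | (S)-5-hydroxy-7-(3-methylbut-2-enyloxy)-8-(3-methylbut-2-enyl)-2-phenylchroman-4-one | CC(C)=CCOc1cc(O)c2c(c1CC=C(C)C)O[C@H](c1ccccc1)CC2=O | target

**Totals**

Total step count: 8. Longest linear sequence: 8 steps (1 → 21).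

**Steps most likely to fail**

Step 5 (key step). The aryl anion may be protonated before acyl transfer (O-arylation without insertion), the alkynoic acid may lose CO2 at 125 °C, the carboxylate may add to the other aryne carbon, or the phenoxide may close 5-exo. Fallback without an aryne, setting out from carbamate 3 and coming back at flavone 16: ortho-lithiation of 3 by the N-silylation and metalation protocol of step 3 (TBSOTf, TMEDA; n-BuLi, −78 °C), quench with prenyl bromide 4 and aqueous work-up would give 3,5-bis(methoxymethoxy)-2-(3-methylbut-2-enyl)phenyl N-isopropylcarbamate F1. A second N-silylation and ortho-lithiation at the remaining carbamate-flanked position (−78 °C, short metalation, so that the ring proton between two oxygen directors is taken before the benzylic-allylic CH2), acylation with N-methoxy-N-methyl-3-phenylpropiolamide and work-up would give 3,5-bis(methoxymethoxy)-2-(3-methylbut-2-enyl)-6-(3-phenylprop-2-ynoyl)phenyl N-isopropylcarbamate F2. Et2NH and DBU in MeCN would then cleave the carbamate to the hydroxyaryl ynone 15; diethylamine adds to the ynone to give (E)-3-(diethylamino)-1-[2-hydroxy-4,6-bis(methoxymethoxy)-3-(3-methylbut-2-enyl)phenyl]-3-phenylprop-2-en-1-one F3, and the amine is expelled on 6-endo ring closure, which gives 16.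

Step 6. Hydride delivery to the hindered β-aryl, β-oxy enone may be slow or poorly face-selective, and C4 may be over-reduced. Fallback setting out from flavone 16 and coming back at 18: 1,4-reduction with LiBH(s-Bu)3 in THF at −78 °C would give racemic 5,7-bis(methoxymethoxy)-8-(3-methylbut-2-enyl)-2-phenylchroman-4-one F4. Kinetic resolution by asymmetric transfer hydrogenation (Cp*RhCl(TsDPEN), HCO2H/Et3N, EtOAc; the catalyst antipode that consumes the (R)-ketone) would reduce the unwanted enantiomer to (2R,4R)-5,7-bis(methoxymethoxy)-8-(3-methylbut-2-enyl)-2-phenylchroman-4-ol F5, from which unreacted (S)-ketone 18 is separated by chromatography; the prenyl alkene is inert to transfer hydrogenation.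

Step 3. The second aryllithium 8 is hindered and may be alkylated slowly, attack prenyl bromide at its tertiary carbon (SN2'), exchange lithium for bromine, or let the carbamoyl group migrate to carbon on warming (anionic ortho-Fries shift); an incomplete first quench would also carry unsilylated material into the second metalation. Fallback with two separate metalations and copper as the carbon nucleophile, setting out from carbamate 3 and coming back at 10: N-silylation, lithiation and TMSCl quench of 3 as in step 3, followed at once by the aqueous NaHSO4 work-up, would give 3,5-bis(methoxymethoxy)-2-(trimethylsilyl)phenyl N-isopropylcarbamate F6, which is freed from regioisomers and unsilylated material by chromatography. Renewed N-silylation and lithiation of F6 (TBSOTf, TMEDA; n-BuLi, −78 °C) lead back through 7 to 8; transmetalation with CuBr·SMe2 at −78 °C would give [2-(N-tert-butyldimethylsilyl-N-isopropylcarbamoyloxy)-4,6-bis(methoxymethoxy)-3-(trimethylsilyl)phenyl]copper F7, which is allylated by prenyl bromide 4 at its primary carbon to give 9, and the work-up gives 10.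

**Further compounds**

F1 | step 5 | 3,5-bis(methoxymethoxy)-2-(3-methylbut-2-enyl)phenyl N-isopropylcarbamate | CC(C)NC(=O)Oc1cc(OCOC)cc(OCOC)c1CC=C(C)C
F2 | step 5 | 3,5-bis(methoxymethoxy)-2-(3-methylbut-2-enyl)-6-(3-phenylprop-2-ynoyl)phenyl N-isopropylcarbamate | CC(C)NC(=O)Oc1c(CC=C(C)C)c(OCOC)cc(OCOC)c1C(=O)C#Cc1ccccc1
F3 | step 5 | (E)-3-(diethylamino)-1-[2-hydroxy-4,6-bis(methoxymethoxy)-3-(3-methylbut-2-enyl)phenyl]-3-phenylprop-2-en-1-one | CCN(CC)/C(=C/C(=O)c1c(O)c(CC=C(C)C)c(OCOC)cc1OCOC)c1ccccc1
F4 | step 6 | racemic 5,7-bis(methoxymethoxy)-8-(3-methylbut-2-enyl)-2-phenylchroman-4-one | CC(C)=CCc1c(OCOC)cc(OCOC)c2c1OC(c1ccccc1)CC2=O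
F5 | step 6 | (2R,4R)-5,7-bis(methoxymethoxy)-8-(3-methylbut-2-enyl)-2-phenylchroman-4-ol | CC(C)=CCc1c(OCOC)cc(OCOC)c2c1O[C@@H](c1ccccc1)C[C@H]2O
F6 | step 3 | 3,5-bis(methoxymethoxy)-2-(trimethylsilyl)phenyl N-isopropylcarbamate | CC(C)NC(=O)Oc1cc(OCOC)cc(OCOC)c1[Si](C)(C)C
F7 | step 3 | [2-(N-tert-butyldimethylsilyl-N-isopropylcarbamoyloxy)-4,6-bis(methoxymethoxy)-3-(trimethylsilyl)phenyl]copper | CC(C)N(C(=O)Oc1c([Cu])c(OCOC)cc(OCOC)c1[Si](C)(C)C)[Si](C)(C)C(C)(C)C
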